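**Retrosynthetic overview**

1. Feature: ring B (C1–C6 plus C10) is made of an oxygen-centred three-carbon unit C4–C5–C6 and a four-carbon diene unit C10–C1–C2–C3; ring A (C6–C10) is the three-atom tether C7–C8–C9 joining their termini C6 and C10.
2. Target 25 ⇐ desilylation and C1 anisoylation ⇐ diol enone 23 ⇐ α-ketol transposition with E1cB epoxide opening ⇐ Rubottom oxidation/epoxidation of cycloadduct 16.
3. 16 ⇐ intramolecular (4+3) cycloaddition of the oxyallyl cation from the tertiary α-chloro ketone 13, forming C6–C10 and C3–C4.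
4. 13 ⇐ methyl ketone 11 ⇐ nitrile 9 ⇐ catalytic asymmetric dienylation of keto nitrile 4 with enyne 5 (sets C9); 4 ⇐ Michael addition/Krapcho from 1 and 2.
5. Ring order: rings A and B both close in step 8; no other ring is formed.

Key step: step 8

Remark: locants C1–C10 of the overview are used for all bicyclic compounds; β is the face of ring B carrying the 6-methyl group, α the opposite face.
Remark: 2 is used as the stabilised commercial ketone and 5 as the geometrically pure E isomer.
Remark: in step 3 the isopropyl group is assumed to act as the larger ketone substituent; the ligand antipode that gives 9R (assumed: the one built on (1R,2R)-cyclohexane-1,2-diamine) is used, and the sense is confirmed on the first run.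

Step 1
Reactants: 1 ethyl 2-cyanopropanoate; 2 4-methylpent-1-en-3-one
Product: 3 ethyl 2-cyano-2,6-dimethyl-5-oxoheptanoate (racemic)
Conditions: K2CO3 (0.1 equiv), EtOH, 0 °C → rt
Reagents that add atoms: none
Why: base-catalysed Michael addition of the acidic cyano ester to the unhindered vinyl ketone forms the C6–C7 bond; C6 is racemic, which is harmless because this centre is ionised in step 8.

Step 2
Reactants: 3 ethyl 2-cyano-2,6-dimethyl-5-oxoheptanoate
Product: 4 2,6-dimethyl-5-oxoheptanenitrile (racemic)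
Conditions: LiCl (2 equiv), H2O (2 equiv), DMSO, 150 °C
Reagents that add atoms: none
Why: Krapcho dealkoxycarbonylation, in which chloride dealkylates the ethyl ester, the α-cyano carboxylate loses CO2 and the nitrile-stabilised carbanion is protonated by water, while the isopropyl ketone is unaffected.

Step 3
Reactants: 4 2,6-dimethyl-5-oxoheptanenitrile; 5 (E)-pent-3-en-1-yne (1.6 equiv)
Product: 8 (5R,6E,8E)-5-hydroxy-2-methyl-5-(propan-2-yl)deca-6,8-dienenitrile (both C2 epimers), via dienylzirconocene chloride 6 (not isolated), via dienyl(methyl)zinc 7 (not isolated)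
Conditions: 5, Cp2Zr(H)Cl, CH2Cl2, rt; Me2Zn, toluene, −78 °C; then 4, Ti(OiPr)4 (1.2 equiv), N,N'-(cyclohexane-1,2-diyl)bis(2-exo-hydroxy-10-camphorsulfonamide) ligand (10 mol %), rt; aq NH4Cl
Reagents that add atoms: none
Why: syn hydrozirconation of the terminal alkyne gives the (1E,3E)-dienylzirconium species 6, zirconium-to-zinc transmetalation gives 7, and its 1,2-addition to the ketone is catalysed by the chiral titanium bis(sulfonamide) diolate (catalytic asymmetric dienylation of ketones), which should set C9 by distinguishing the branched isopropyl group from the unbranched chain; the nitrile is inert.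

Step 4
Reactants: 8 (5R,6E,8E)-5-hydroxy-2-methyl-5-(propan-2-yl)deca-6,8-dienenitrile
Product: 9 (5R,6E,8E)-2-methyl-5-(propan-2-yl)-5-[(triethylsilyl)oxy]deca-6,8-dienenitrile (both C2 epimers)
Conditions: TESOTf, 2,6-lutidine, CH2Cl2, −78 → 0 °C
Reagents that add atoms: triethylsilyl trifluoromethanesulfonate, CC[Si](CC)(CC)OS(=O)(=O)C(F)(F)F
Why: a silyl triflate with a hindered pyridine base silylates even the tertiary alcohol (silyl ether protection), which must be masked so that the oxygen cannot capture the cation of step 8; the medium stays basic, so the dienylic C–O bond should not ionise.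

Step 5
Reactants: 9 (5R,6E,8E)-2-methyl-5-(propan-2-yl)-5-[(triethylsilyl)oxy]deca-6,8-dienenitrile
Product: 11 (6R,7E,9E)-3-methyl-6-(propan-2-yl)-6-[(triethylsilyl)oxy]undeca-7,9-dien-2-one (both C3 epimers), via lithium ketimide 10 (not isolated)
Conditions: MeLi (1.5 equiv), Et2O, −78 → 0 °C; then AcOH/NaOAc buffer (pH 5), H2O, 0 °C
Reagents that add atoms: methyllithium, [Li]C; water, O
Why: methyllithium adds only once to the nitrile because the N-lithio ketimine 10 is not electrophilic, and buffered hydrolysis of the imine liberates the methyl ketone at a pH the tertiary dienylic silyl ether should tolerate (nitrile-to-ketone conversion); 9 recovered after competing α-deprotonation can be recycled.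

Step 6
Reactants: 11 (6R,7E,9E)-3-methyl-6-(propan-2-yl)-6-[(triethylsilyl)oxy]undeca-7,9-dien-2-one
Product: 12 (6R,7E,9E)-3-methyl-6-(propan-2-yl)-6-[(triethylsilyl)oxy]-2-[(trimethylsilyl)oxy]undeca-2,7,9-triene (2E/2Z mixture)
Conditions: TMSCl (2 equiv), NaI (2 equiv), Et3N (3 equiv), MeCN, rt
Reagents that add atoms: chlorotrimethylsilane, C[Si](C)(C)Cl
Why: silylation under equilibrating conditions (iodotrimethylsilane formed in the flask, amine base) should favour the more substituted, tetrasubstituted enol ether of the α-branched methyl ketone (thermodynamic silyl enol ether formation); the minor terminal isomer would give the chloromethyl ketone in step 7, which is removed by chromatography.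

Step 7
Reactants: 12 (6R,7E,9E)-3-methyl-6-(propan-2-yl)-6-[(triethylsilyl)oxy]-2-[(trimethylsilyl)oxy]undeca-2,7,9-triene
Product: 13 (6R,7E,9E)-3-chloro-3-methyl-6-(propan-2-yl)-6-[(triethylsilyl)oxy]undeca-7,9-dien-2-one (both C3 epimers)
Conditions: NCS (1.05 equiv), NaHCO3, THF, −78 → 0 °C
Reagents that add atoms: N-chlorosuccinimide, O=C1CCC(=O)N1Cl
Why: electrophilic chlorination of the electron-rich silyl enol ether places chlorine on the enol carbon C6 without acid, and the less nucleophilic conjugated diene should be left alone; the C–Cl centre forms as both epimers, which is harmless because it ionises in step 8.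

Step 8
Reactants: 13 (6R,7E,9E)-3-chloro-3-methyl-6-(propan-2-yl)-6-[(triethylsilyl)oxy]undeca-7,9-dien-2-one
Product: 16 (3R,6S,9R,10R)-3β,6β-dimethyl-9α-(propan-2-yl)-9β-[(triethylsilyl)oxy]-10α-H-bicyclo[5.3.0]dec-1-en-5-one (overview locants; trans-fused), via sodium enolate 14 (not isolated), via oxyallyl cation 15 (not isolated)
Conditions: NaOCH2CF3 (2 equiv), CF3CH2OH (0.02 M), −10 °C → rt
Reagents that add atoms: none
Why: Trifluoroethoxide removes a C4 proton to give enolate 14, which expels chloride from the tertiary C6 to give the 2-oxidoallyl cation 15; C6 then bonds to C10 and C4 to C3 of the s-cis (E,E)-diene in a concerted asynchronous or stepwise (4+3) process, as in the known intramolecular oxyallyl cation cycloadditions of α-halo ketones with tethered 1,3-dienes that give hydroazulenones. Ring A closes by the C6–C10 bond across the three-atom tether C7–C8–C9 (5-exo with respect to C10=C1), and ring B closes as the seven-membered ring from the three-carbon unit C4–C5–C6 and the four-carbon unit C10–C1–C2–C3 through C6–C10 and C3–C4. The tether can span C6 and C10 only when it lies syn to the oxido oxygen, and the extended arrangement, in which the C5–O unit points away from the diene, should then place the 6-methyl group and H-10 trans (trans ring fusion). The diene face is chosen by the allylic stereocentre C9: with C8 held on the reacting face by the tether, the isopropyl group should take the position remote from C1 and the silyloxy group the position next to it, so that the 9-oxygen ends cis to C1 and trans to H-10 (C10 R in 16). Suprafacial addition to the (E,E)-diene fixes the 3-methyl group cis to C9 on ring B, a centre that is made planar in step 11. The step needs cycloaddition to outrun capture of 15 by solvent, Favorskii contraction and proton loss; the weakly nucleophilic fluoroalcohol, high dilution and the gem-disubstituted five-membered tether should secure this, and both C3 epimers of 13 give the same cation.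

Step 9
Reactants: 16 cycloadduct (3β,6β-dimethyl-9β-silyloxy dec-1-en-5-one)
Product: 17 trimethylsilyl enol ether of 16 (C4=C5–OSiMe3; C1=C2 retained)
Conditions: TMSOTf (1.3 equiv), Et3N (2 equiv), CH2Cl2, 0 °C
Reagents that add atoms: trimethylsilyl trifluoromethanesulfonate, C[Si](C)(C)OS(=O)(=O)C(F)(F)F
Why: soft enolisation with silyl triflate and amine gives the only possible enol ether, C4=C5, because C6 is quaternary (silyl enol ether formation).

Step 10
Reactants: 17 trimethylsilyl enol ether of 16
Product: 20 1α,2α-epoxy-3β,6β-dimethyl-9α-(propan-2-yl)-9β-[(triethylsilyl)oxy]-4α-[(trimethylsilyl)oxy]bicyclo[5.3.0]decan-5-one (overview locants), via silyloxy oxirane 18 (not isolated), via α-silyloxy ketone 19 (not isolated)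
Conditions: mCPBA (2.5 equiv), NaHCO3, CH2Cl2, −20 °C → rt; aq Na2S2O3/NaHCO3 work-up
Reagents that add atoms: 3-chloroperoxybenzoic acid, OOC(=O)c1cccc(Cl)c1
Why: Rubottom oxidation, in which the peracid epoxidises the silyl enol ether from the α-face (the β-face is covered by the 6β- and 3β-methyl groups) and the silyloxy oxirane 18 opens with 1,4-silyl shift to the α-silyloxy ketone 19, after which the second equivalent should epoxidise the cis-disubstituted C1=C2 bond (Prilezhaev epoxidation) anti to the axial 6β-methyl group to set the 1α,2α-epoxide.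

Step 11
Reactants: 20 1α,2α-epoxy-4α-(trimethylsilyloxy)-5-ketone
Product: 23 1α,5β-dihydroxy-3,6β-dimethyl-9α-(propan-2-yl)-9β-[(triethylsilyl)oxy]-10α-H-bicyclo[5.3.0]dec-2-en-4-one (overview locants), via epoxy ketol 21 (not isolated), via transposed epoxy ketol 22 (not isolated)
Conditions: K2CO3 (0.5 equiv), MeOH (degassed, argon), 0 °C → rt; AcOH quench
Reagents that add atoms: none
Why: methanolysis frees ketol 21, which tautomerises through the enediol (only H-4 is enolisable, C6 being quaternary; α-ketol transposition of the Lobry de Bruyn–Alberda van Ekenstein type) to 22 with protonation of C5 on the α-face anti to the 6β-methyl group (5β-OH), and the new C4 ketone then triggers E1cB opening of the β,γ-epoxide through the C3 enolate to the conjugated 1α-hydroxy-2-en-4-one, which drains the equilibria.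

Step 12
Reactants: 23 1α,5β-dihydroxy-2-en-4-one (9-O-triethylsilyl)
Product: 24 1α-(4-methoxybenzoyloxy)-5β-hydroxy-3,6β-dimethyl-9α-(propan-2-yl)-9β-[(triethylsilyl)oxy]-10α-H-bicyclo[5.3.0]dec-2-en-4-one (overview locants)
Conditions: 4-MeOC6H4COCl (1.2 equiv), pyridine, DMAP (0.1 equiv), CH2Cl2, 0 °C
Reagents that add atoms: 4-methoxybenzoyl chloride, COc1ccc(cc1)C(Cl)=O
Why: nucleophile-catalysed acylation by the acid chloride should take place at the allylic C1 hydroxyl, because the C5 hydroxyl is hydrogen-bonded to the C4 carbonyl and flanked by the quaternary C6 and the tertiary silyl ether is inert; no stereocentre is touched.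

Step 13
Reactants: 24 1α-(4-methoxybenzoyloxy)-5β-hydroxy-2-en-4-one (9-O-triethylsilyl)
Product: 25 (3R,3aS,4S,8R,8aS)-3,8-dihydroxy-6,8a-dimethyl-7-oxo-3-(propan-2-yl)-1,2,3,3a,4,7,8,8a-octahydroazulen-4-yl 4-methoxybenzoate (overview locants: 1S,5R,6S,9R,10S)
Conditions: HF·pyridine, pyridine, THF, 0 °C → rt
Reagents that add atoms: none
Why: fluoride-assisted cleavage of the Si–O bond by buffered HF·pyridine removes the tertiary triethylsilyl ether (silyl ether deprotection) without affecting the aryl ester, the enone or the α-ketol, and no stereocentre is affected.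

**Compound list**

1 | ethyl 2-cyanopropanoate | CCOC(=O)C(C)C#N | starting material
2 | 4-methylpent-1-en-3-one | C=CC(=O)C(C)C | starting material
3 | ethyl 2-cyano-2,6-dimethyl-5-oxoheptanoate (racemic) | CCOC(=O)C(C)(C#N)CCC(=O)C(C)C | intermediate
4 | 2,6-dimethyl-5-oxoheptanenitrile (racemic) | N#CC(C)CCC(=O)C(C)C | intermediate
5 | (E)-pent-3-en-1-yne | C/C=C/C#C | starting material
6 | chlorobis(cyclopentadienyl)[(1E,3E)-penta-1,3-dien-1-yl]zirconium (formed in the flask; cyclopentadienyl rings written σ-bonded) | C/C=C/C=C/[Zr](Cl)(C1C=CC=C1)C1C=CC=C1 | intermediate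
7 | methyl[(1E,3E)-penta-1,3-dien-1-yl]zinc (formed in the flask) | C/C=C/C=C/[Zn]C | intermediate
8 | (5R,6E,8E)-5-hydroxy-2-methyl-5-(propan-2-yl)deca-6,8-dienenitrile (both C2 epimers) | N#CC(C)CC[C@@](O)(C(C)C)/C=C/C=C/C | intermediate
9 | (5R,6E,8E)-2-methyl-5-(propan-2-yl)-5-[(triethylsilyl)oxy]deca-6,8-dienenitrile (both C2 epimers) | N#CC(C)CC[C@@](O[Si](CC)(CC)CC)(C(C)C)/C=C/C=C/C | intermediate
10 | N-lithio ketimine of 11 (formed in the flask) | [Li]N=C(C)C(C)CC[C@@](O[Si](CC)(CC)CC)(C(C)C)/C=C/C=C/C | intermediate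
11 | (6R,7E,9E)-3-methyl-6-(propan-2-yl)-6-[(triethylsilyl)oxy]undeca-7,9-dien-2-one (both C3 epimers) | CC(=O)C(C)CC[C@@](O[Si](CC)(CC)CC)(C(C)C)/C=C/C=C/C | intermediate
12 | (6R,7E,9E)-3-methyl-6-(propan-2-yl)-6-[(triethylsilyl)oxy]-2-[(trimethylsilyl)oxy]undeca-2,7,9-triene (2E/2Z mixture) | CC(O[Si](C)(C)C)=C(C)CC[C@@](O[Si](CC)(CC)CC)(C(C)C)/C=C/C=C/C | intermediate
13 | (6R,7E,9E)-3-chloro-3-methyl-6-(propan-2-yl)-6-[(triethylsilyl)oxy]undeca-7,9-dien-2-one (both C3 epimers) | CC(=O)C(C)(Cl)CC[C@@](O[Si](CC)(CC)CC)(C(C)C)/C=C/C=C/C | intermediate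
14 | sodium enolate of 13 (C4=C5 enolate; formed in the flask) | [Na+].[O-]C(=C)C(C)(Cl)CC[C@@](O[Si](CC)(CC)CC)(C(C)C)/C=C/C=C/C | intermediate
15 | 2-oxidoallyl cation C4–C5(O)–C6 tethered to the dienyl silyl ether (formed in the flask) | [O-]C(=C)[C+](C)CC[C@@](O[Si](CC)(CC)CC)(C(C)C)/C=C/C=C/C | intermediate
16 | (3R,6S,9R,10R)-3β,6β-dimethyl-9α-(propan-2-yl)-9β-[(triethylsilyl)oxy]-10α-H-bicyclo[5.3.0]dec-1-en-5-one (overview locants; trans-fused) | C1=C[C@H](C)CC(=O)[C@@]2(C)CC[C@@](O[Si](CC)(CC)CC)(C(C)C)[C@H]12 | intermediate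
17 | trimethylsilyl enol ether of 16 (C4=C5–OSiMe3, C1=C2) | C1=C[C@H](C)C=C(O[Si](C)(C)C)[C@@]2(C)CC[C@@](O[Si](CC)(CC)CC)(C(C)C)[C@H]12 | intermediate
18 | 4α,5α-epoxy-5β-(trimethylsilyloxy) derivative of 17 (silyloxy oxirane; formed in the flask) | C1=C[C@H](C)[C@H]3O[C@@]3(O[Si](C)(C)C)[C@@]2(C)CC[C@@](O[Si](CC)(CC)CC)(C(C)C)[C@H]12 | intermediate
19 | 4α-(trimethylsilyloxy)-5-ketone with C1=C2 retained (formed in the flask) | C1=C[C@H](C)[C@@H](O[Si](C)(C)C)C(=O)[C@@]2(C)CC[C@@](O[Si](CC)(CC)CC)(C(C)C)[C@H]12 | intermediate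
20 | 1α,2α-epoxy-4α-(trimethylsilyloxy)-5-ketone (3β,6β-dimethyl, 9β-OSiEt3, 9α-isopropyl, 10α-H) | O1[C@H]2[C@@H]1[C@H](C)[C@@H](O[Si](C)(C)C)C(=O)[C@@]3(C)CC[C@@](O[Si](CC)(CC)CC)(C(C)C)[C@H]23 | intermediate
21 | 1α,2α-epoxy-4α-hydroxy-5-ketone (formed in the flask) | O1[C@H]2[C@@H]1[C@H](C)[C@@H](O)C(=O)[C@@]3(C)CC[C@@](O[Si](CC)(CC)CC)(C(C)C)[C@H]23 | intermediate
22 | 1α,2α-epoxy-5β-hydroxy-4-ketone (formed in the flask) | O1[C@H]2[C@@H]1[C@H](C)C(=O)[C@H](O)[C@@]3(C)CC[C@@](O[Si](CC)(CC)CC)(C(C)C)[C@H]23 | intermediate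
23 | 1α,5β-dihydroxy-3,6β-dimethyl-9α-(propan-2-yl)-9β-[(triethylsilyl)oxy]-10α-H-bicyclo[5.3.0]dec-2-en-4-one | O[C@H]2C=C(C)C(=O)[C@H](O)[C@@]3(C)CC[C@@](O[Si](CC)(CC)CC)(C(C)C)[C@H]23 | intermediate
24 | 1α-(4-methoxybenzoyloxy)-5β-hydroxy-3,6β-dimethyl-9α-(propan-2-yl)-9β-[(triethylsilyl)oxy]-10α-H-bicyclo[5.3.0]dec-2-en-4-one | COc1ccc(C(=O)O[C@H]2C=C(C)C(=O)[C@H](O)[C@@]3(C)CC[C@@](O[Si](CC)(CC)CC)(C(C)C)[C@H]23)cc1 | intermediate
25 | (3R,3aS,4S,8R,8aS)-3,8-dihydroxy-6,8a-dimethyl-7-oxo-3-(propan-2-yl)-1,2,3,3a,4,7,8,8a-octahydroazulen-4-yl 4-methoxybenzoate (CNP0299970.1) | COc1ccc(C(=O)O[C@H]2C=C(C)C(=O)[C@H](O)[C@@]3(C)CC[C@@](O)(C(C)C)[C@H]23)cc1 | target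

**Step count**

Total: 13 steps. Longest linear sequence: 13 steps (1 and 2 to 25); enyne 5 enters in step 3.

**Steps most likely to fail**

1. Step 8. The cation may be intercepted before it cyclises (capture by trifluoroethoxide or by the C9 silyloxy oxygen, Favorskii contraction through the cyclopropanone, proton loss to the enone). The discrimination between extended and compact transition states, or between the two diene faces, may also be poor. The fallback sets out from 13 and returns at 16. TMSOTf/Et3N (CH2Cl2, −78 °C) converts 13, which can enolise only towards C4, into (6R,7E,9E)-3-chloro-3-methyl-6-(propan-2-yl)-6-[(triethylsilyl)oxy]-2-[(trimethylsilyl)oxy]undeca-1,7,9-triene F1. Chloride abstraction with AgBF4 and 2,6-di-tert-butylpyridine in CH2Cl2/MeNO2 at −78 °C gives the 2-(silyloxy)allyl cation, a more electrophilic partner generated without base or nucleophilic solvent. Its intramolecular (4+3) cycloaddition and loss of the silyl group should give 16.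

2. Step 11. Under the equilibrating basic conditions C5 may epimerise or the enediol may be oxidised, and the acylation that follows in step 12 may not discriminate between the two secondary hydroxyls. The fallback sets out from 17 and returns at 25.
 - Saegusa–Ito dehydrogenation of 17 (Pd(OAc)2, divalent palladium, MeCN) gives the 3,6β-dimethyl-9β-(triethylsilyloxy)bicyclo[5.3.0]deca-1,3-dien-5-one F2.
 - Luche reduction (NaBH4, CeCl3·7H2O, MeOH, −78 °C) adds hydride on the α-face, anti to the 6β-methyl group, to give the 5β-hydroxy-1,3-diene F3.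
 - TBSOTf/2,6-lutidine gives the 5β-(tert-butyldimethylsilyloxy)-1,3-diene F4.
 - mCPBA/NaHCO3 epoxidises the trisubstituted C3=C4 bond anti to the 5β-silyloxy group to give the 3α,4α-epoxy-1-ene F5.
 - Pd(PPh3)4 (zerovalent palladium) with 4-methoxybenzoic acid in THF opens the vinyl epoxide by syn 1,4-addition (ionisation and carboxylate attack each with inversion), giving the 1α-(4-methoxybenzoyloxy)-4α-hydroxy-2-ene F6.
 - Dess–Martin oxidation gives the 1α-(4-methoxybenzoyloxy)-5β-silyloxy-2-en-4-one F7, and HF·pyridine removes both silyl groups to give 25.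
 
 C5 is then set by hydride delivery, C1 by the double inversion, and the ester is introduced with no other free hydroxyl present.

3. Step 3. Enantioface discrimination between the isopropyl group and the unbranched chain of the dialkyl ketone may be insufficient. The fallback sets out from 4 and returns at 8. Dienylzinc 7 is added to 4 with Ti(OiPr)4 but without the chiral ligand, and the racemic alcohol is resolved by preparative chromatography on a chiral stationary phase. The (5S,6E,8E)-5-hydroxy-2-methyl-5-(propan-2-yl)deca-6,8-dienenitrile F8 is set aside and the (5R) series is carried on as 8.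

**Further compounds**

F1 | step 8 | (6R,7E,9E)-3-chloro-3-methyl-6-(propan-2-yl)-6-[(triethylsilyl)oxy]-2-[(trimethylsilyl)oxy]undeca-1,7,9-triene | C=C(O[Si](C)(C)C)C(C)(Cl)CC[C@@](O[Si](CC)(CC)CC)(C(C)C)/C=C/C=C/C
F2 | step 11 | 3,6β-dimethyl-9α-(propan-2-yl)-9β-[(triethylsilyl)oxy]-10α-H-bicyclo[5.3.0]deca-1,3-dien-5-one | C1=CC(C)=CC(=O)[C@@]2(C)CC[C@@](O[Si](CC)(CC)CC)(C(C)C)[C@H]12
F3 | step 11 | 5β-hydroxy-1,3-diene (from F2) | C1=CC(C)=C[C@H](O)[C@@]2(C)CC[C@@](O[Si](CC)(CC)CC)(C(C)C)[C@H]12
F4 | step 11 | 5β-(tert-butyldimethylsilyloxy)-1,3-diene | C1=CC(C)=C[C@H](O[Si](C)(C)C(C)(C)C)[C@@]2(C)CC[C@@](O[Si](CC)(CC)CC)(C(C)C)[C@H]12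
F5 | step 11 | 3α,4α-epoxy-5β-(tert-butyldimethylsilyloxy)-1-ene | C1=C[C@@]3(C)O[C@H]3[C@H](O[Si](C)(C)C(C)(C)C)[C@@]2(C)CC[C@@](O[Si](CC)(CC)CC)(C(C)C)[C@H]12
F6 | step 11 | 1α-(4-methoxybenzoyloxy)-4α-hydroxy-5β-(tert-butyldimethylsilyloxy)-2-ene | COc1ccc(C(=O)O[C@H]2C=C(C)[C@@H](O)[C@H](O[Si](C)(C)C(C)(C)C)[C@@]3(C)CC[C@@](O[Si](CC)(CC)CC)(C(C)C)[C@H]23)cc1
F7 | step 11 | 1α-(4-methoxybenzoyloxy)-5β-(tert-butyldimethylsilyloxy)-2-en-4-one | COc1ccc(C(=O)O[C@H]2C=C(C)C(=O)[C@H](O[Si](C)(C)C(C)(C)C)[C@@]3(C)CC[C@@](O[Si](CC)(CC)CC)(C(C)C)[C@H]23)cc1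
F8 | step 3 | (5S,6E,8E)-5-hydroxy-2-methyl-5-(propan-2-yl)deca-6,8-dienenitrile | N#CC(C)CC[C@](O)(C(C)C)/C=C/C=C/C
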